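All runs were generated by integration for an exercise; the scatter is artificial.

In the steps proposed for this flask, each initiator that reacts leaves one living end, two living ends can rest together as a resting dimer, and a living end that meets transfer agent becomes a dead chain, so [initiator] + [living end] + 2[resting dimer] + [dead chain] stays at the charge of 0.50 mM.

in all of them: initiator 0.50 mM

|  | free monomer | transfer agent | temperature | remark | time |
|---|---|---|---|---|---|
| alpha | 0.020 M | 6 mM | 90 °C | the very flask that is asked about, followed so far |  |
| theta | 0.010 M | 6 mM | 96 °C | run made earlier |  |
| flask | 0.020 M | 6.00 mM | 90 °C |  | 5.0 d |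

- alpha (time / h: monomer in chains / %): 5.00: 13.1; 15.0: 25.2; 25.0: 31.5; 40.0: 33.0; 60.0: 36.4; 72.0: 36.0; 96.0: 38.2
- theta (time / h: monomer in chains / %): 0.250: 3.1; 0.667: 4.2; 1.33: 5.8; 2.00: 10.2; 2.50: 11.0; 3.00: 12.7; 4.00: 16.1

(scatter of a reading: 1 percentage point)

- grey: at 5.0 d add initiator, 50.0% of the amount charged, then wait 10 d
- ochre: at 5.0 d raise the temperature by 25 K, then wait 10 d
- violet: at 5.0 d take out 90% of the monomer in chains then present, then wait 10 d
- amber: change nothing and wait 10 d more

- monomer in chains that was removed still counts
- steps that have been proposed: free monomer + initiator -> living end + monomer in chains; free monomer + living end -> monomer in chains + living end; living end + transfer agent -> dead chain; monomer in chains + initiator <-> isomer of the product + initiator; 2 living end <-> resting dimer; free monomer <-> dormant form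
- additions bring no volume worth counting

- monomer in chains, in percent of the free monomer first charged, at 5.0 d
- the remedy with the largest gain of monomer in chains, or "none" below 2 percentage points (grey / ochre / violet / amber / none)
- monomer in chains present, with what was taken out counted in, in percent of the free monomer first charged, after grey
- monomer in chains present, with what was taken out counted in, in percent of the free monomer first charged, after amber

I have to settle what the next run of this flask charges, changes and leaves. Initiator is charged at 0.50 mM, less than the 6.00 mM of transfer agent. If every living end ends on one transfer agent, the transfer agent loses 8.33% of its own charge and no more, and I call this share the transfer ceiling. That ceiling lies under the full charge, so I leave the transfer agent as it is.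

The alpha readings climb to 31.5% at 25.0 h and go from 36.0% at 72.0 h to 38.2% at 96.0 h, with a scatter of 1 percentage point, so I take that last reading as my figure for 5.0 d and expect amber above it, by an amount these readings do not give. Initiator also stands in a proposed step that turns monomer in chains into isomer of the product, so added initiator may take from what the flask already holds, and I hold it back. Theta differs from alpha in free monomer, 0.010 M against 0.020 M, and in temperature, 96 °C against 90 °C, and its last reading stands at 4.00 h, so it does not show what heat does to this flask at 5.0 d, and I name no remedy from it.

The forecast gives 37.5% at 5.0 d, within 35.5% to 39.5%, and 38% after amber. It chooses grey, with 49.5%, holding that “Initiator is the likely limiter”, and there it parts from my holding initiator back.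

The flask gives 38.2% at 5.0 d, 42.6% after amber and 25.6% after grey, and ochre gains most, 9.7 points.

    free monomer + initiator → living end + monomer in chains (k = 134 /M/h, Ea = 75.0 kJ/mol)
    free monomer + living end → monomer in chains + living end, rate k2*[living end]*[free monomer] (k = 695 /M/h, Ea = 72.0 kJ/mol)
    living end + transfer agent → dead chain (kL = 10.5 /M/h, Ea = 70.0 kJ/mol)
    monomer in chains + initiator ⇌ isomer of the product + initiator, rate k4*[initiator]*[monomer in chains] forward; the back reaction follows from the equilibrium constant (K = 0.930, k = 882 /M/h, Ea = 55.0 kJ/mol, ΔH = −33.0 kJ/mol)
    2 living end ⇌ resting dimer, settled at all times (K = 1.48 × 10⁵ /M, ΔH = −37.0 kJ/mol)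
    free monomer ⇌ dormant form (K = 28.6, k = 0.0511 /h, Ea = 111 kJ/mol, ΔH = −32.0 kJ/mol)
    (constants at 90 °C)

In this flask initiator stands at 0% by 12.0 h, with isomer of the product at 0.306%, while free monomer goes into chains and into the dormant form, which holds 61.3% of the charge at 60.0 h. Living ends then turn into dead chain, which reaches 5.00 × 10⁻⁴ M at 1200 h with transfer agent at 91.7%, the ceiling of 8.33% reached. Grey brings initiator back beside monomer in chains, whose forward half-life in the isomer step, with initiator as charged, is 1.6 h, shorter than 5.0 d. The neighbour with 0.024 M of transfer agent has a ceiling of 2.08%, and at 120 h it holds dead chain 5.00 × 10⁻⁴ M, transfer agent 97.9% and monomer in chains 33.8%.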